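The readings are simulated for an exercise, and the scatter is random.

A slope of 0.224 L mol⁻¹ h⁻¹ is the number we carry. It is how fast the inverse of S climbs in the dusk run from 5.0 h to 15 h, where S is the concentration of starting material. As a reading, it carries the scatter.

| flask | starting material | coupling partner | free catalyst | product | time |
|---|---|---|---|---|---|
| summer | 0.300 M | 0.600 M | 0.00300 M |  |  |
| dusk | 0.120 M | 0.420 M | 0.00300 M |  |  |
| midnight | 0.300 M | 0.600 M | 0.00300 M | 0.150 M |  |
| spring | 0.300 M | 0.200 M | 0.00150 M |  | 15 h |

- summer run (time / h: [starting material] / M): 2.5: 0.224; 5.0: 0.179; 7.5: 0.158; 10: 0.144; 12: 0.140; 15: 0.128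
- dusk run (time / h: [starting material] / M): 2.5: 0.096; 5.0: 0.083; 7.5: 0.084; 10: 0.078; 12: 0.069; 15: 0.070
- midnight run (time / h: [starting material] / M): 2.5: 0.223; 5.0: 0.186; 7.5: 0.159; 10: 0.145; 12: 0.137; 15: 0.128

(each reading ± 0.003 M)

* starting material in the spring run at 15 h, as a share of the starting material charged

- Overall: starting material + coupling partner -> product, with free catalyst as catalyst.
- Constant volume, constant temperature.

1. First instants. Summer loses 0.0760 M of starting material by 2.5 h. Midnight, charged with 0.150 M of product, loses 0.0770 M, so added product shows no effect in these readings. The inverse of S climbs at 0.452 L mol⁻¹ h⁻¹ in summer, twice the late dusk slope.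

2. Middle. Summer and dusk have the same excess of coupling partner, 0.300 M, and dusk starts near summer's last reading. Yet the first rate of loss read in the dusk run is 9.60 mM h⁻¹, higher than the last one read in the summer run, 4.00 mM h⁻¹. So these two runs read slower late in a flask than early at like concentrations.

3. End. A loss that goes with S squared makes the inverse of S climb in a straight line at one slope, whatever the charge. The fraction left is then one over (one plus slope × charge × time). We test this on summer: starting from its 5.0 h reading, the dusk slope gives 0.128 M at 15 h, and the reading is 0.128 M.

4. Spring. Here the coupling partner is the limiting reagent, at 0.200 M against 0.300 M of starting material, and the catalyst is half that of summer. Our own reckoning puts the whole late slope on this loss, so the fraction left by pairing is 49.8 %.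

The forecast says 85 %, well above ours, on the grounds “That leaves catalyst death”.

The flask gives 61.4 %.

    2 free catalyst ⇌ catalyst dimer, settled at all times (6530 L mol⁻¹)
    catalyst dimer + starting material + coupling partner → product + catalyst dimer (160.2 L² mol⁻² h⁻¹)
    coupling partner → lost reagent (0.1789 h⁻¹)
    2 starting material → homo dimer (0.05796 L mol⁻¹ h⁻¹)

Spring keeps more than our 49.8 % and less than the forecast's figure. Without the turning of starting material into homo dimer, spring would keep 91.5 %, so that step costs 30 percentage points. Our rule, now with twice the pairing constant as the slope, leaves 65.7 % by pairing. Multiplying the two fractions left gives 60.1 %, against 61.4 % in the spring flask.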